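You cannot get open intermediate out of this flask without some of it passing on to target, and target is what eats substrate.

    substrate → open intermediate (k1 = 0.33 h⁻¹)
    partner → second intermediate (k2 = 0.58 h⁻¹)
    open intermediate + second intermediate ⇌ target (K3 = 1.7 M⁻¹, k3 = 8.0 M⁻¹ h⁻¹)
    substrate + target → side product (k4 = 9.1 M⁻¹ h⁻¹)

the same everywhere: substrate 0.20 M
- ochre: partner 0.190 M (fed, over 12.0 h); time 15 h; all but partner at the start; partner goes in evenly over 12.0 h, the run ends at 15 h
- green: partner 0.190 M; a single well-mixed tank run continuously and read at steady state, 15 h in it on average
- amber: partner 0.190 M; time 15 h; a closed flask charged with all of it at once and left for 15 h
- violet: partner 0.190 M; one stirred flow tank at steady state, fed with the mixture as stated, mean residence time 75.0 h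

- a species is counted by the substrate in it: one side product counts as two
- the stated concentrations are those of everything mixed, before any reaction; amounts are the same in each set-up
- the feed brings no volume worth counting
- run time (ochre): 15 h

- the set-up with the highest amount of open intermediate at the outlet or at the end, in percent of the substrate put in ("none" if the first two lie within 2 percentage points) (ochre / green / amber / violet / none)
- amount of open intermediate at the outlet or at the end, in percent of the substrate put in, ochre
- amount of open intermediate at the outlet or at the end, in percent of the substrate put in, green
- amount of open intermediate at the outlet or at the end, in percent of the substrate put in, amber
- amount of open intermediate at the outlet or at the end, in percent of the substrate put in, violet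

So I carry one quantity, the break-even target concentration, c(break-even) = k1/k4 = 0.0363 M: at that c(target), substrate goes to side product as fast as it opens. At any c(target), the leak share of the substrate consumed, a selectivity, is c(target)/(c(target) + c(break-even)). Each leaked substrate costs two units, itself and one target.

How high can target stand? The equilibrium relaxes in about 0.128 h, far shorter than the mean life of substrate, 3.03 h. I therefore treat the target equilibrium as standing at every moment, and since K3 times cA is 0.340, below one, I treat target as a small correction to the two intermediates. With full charges, K3·cA·cD/(1 + K3(cA + cD)) gives 0.0388 M, which is 1.07 times break-even, so the leak has to be reckoned.

What does a long-stay tank give, with substrate beside steady target? For violet, try c(target) = 0.01451 M. The leak share is 28.6%, which leaves 0.0857 M of open intermediate plus target and 0.133 M of second intermediate. The same correction returns 0.01411 M, close to the trial. My violet figure is 35.8%, and I carry it to green.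

What does dosing change? In ochre, a quarter of the partner is in by the mean life of substrate, so I scale the leak share to 7.22%. The same correction then gives 69.5%. Amber has its partner at once, so I expect a larger leak and a lower figure than ochre. I put ochre first.

The forecast names ochre, with 67%, 35.4%, 47% and 35.8% for ochre, green, amber and violet, and it credits the “slow partner feed”.

The simulation puts ochre first: ochre 67.7%, green 35.4%, amber 49.6%, violet 35.8%.

Ochre's open intermediate stands mainly because target runs back to open intermediate and second intermediate: with that backward run struck out, ochre reads 8.74% against 67.7%. Green's target reading, 6.36% of the charge, gives a leak share of 26.0% through c(break-even). Its side product reading, halved and set against the substrate consumed, gives 26.0%. Violet's target reading, 7.04%, gives a share of 28.0%, so side product should count 54.3% of the charge, and violet's balance of readings leaves 54.3%.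

(All constants were drawn at random within sensible limits; no experiment stands behind them.)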